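**Assumption:** Peruvinide C has no stereocentre (it is achiral), so no stereocontrol is needed; the stereocentres of 3, 4 and 5 are formed racemic and disappear on aromatisation.

## Retrosynthetic overview

1. Depside C(=O)–O bond: 19 ⇒ acid 9 (2-OH as benzyl ether) + phenol 16 (5-pentylpyrogallol with two adjacent OH masked as a diphenylmethylene ketal); one hydrogenolysis removes both groups last.
2. Acid 9 ⇒ methyl 2,4-dihydroxy-6-propylbenzoate 6 ⇒ cyclohexenone 4 ⇒ dimethyl malonate 1 + (E)-hept-3-en-2-one 2, joined by intermolecular Michael addition (key C–C bond) and closed by Dieckmann/Claisen condensation.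
3. Phenol 16 ⇒ 5-pentylpyrogallol 15 ⇒ 3,4,5-trimethoxybenzaldehyde 10 (Wittig, hydrogenation, BBr3).
4. Ring order: the resorcylate carbocycle is built first (step 1, aromatised in step 2); the pyrogallol ring is bought; the benzodioxole ketal ring (step 9) is protective only and is opened in the last step.

## Route

**Step 1**
Reactants: 1 dimethyl malonate; 2 (E)-hept-3-en-2-one
Product: 4 methyl 2-hydroxy-4-oxo-6-propylcyclohex-2-ene-1-carboxylate (racemic, enol form of the 2,4-dione), via Michael adduct 3 (not isolated)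
Conditions: NaOMe (1.1 eq), MeOH, reflux, 4 h; then aq. HCl to pH 3, 0 °C
Reagents that add atoms: none
Why: The malonate enolate adds to the enone in an intermolecular Michael addition (forming the future ring bond C1–C6), and the methyl-ketone enolate of 3 then closes the six-membered ring by intramolecular Claisen (Dieckmann) condensation onto one ester; the two stereocentres form racemic and are erased in step 2.

**Step 2**
Reactants: 4 methyl 2-hydroxy-4-oxo-6-propylcyclohex-2-ene-1-carboxylate
Product: 6 methyl 2,4-dihydroxy-6-propylbenzoate, via bromo-dione 5 (not isolated)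
Conditions: Br2 (1.0 eq), DMF, 0 °C, 1 h; then 80 °C, 12 h
Reagents that add atoms: none
Why: Electrophilic bromination of the enolised 1,3-dione followed by thermal dehydrobromination and tautomerisation gives the resorcylate (bromination–dehydrohalogenation aromatisation), with the ester kept because the temperature stays well below that needed for demethoxycarbonylation.

**Step 3**
Reactants: 6 methyl 2,4-dihydroxy-6-propylbenzoate
Product: 7 methyl 2-hydroxy-4-methoxy-6-propylbenzoate
Conditions: MeI (1.1 eq), K2CO3 (1.2 eq), acetone, rt → 40 °C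
Reagents that add atoms: iodomethane, CI
Why: Williamson etherification is selective for the 4-OH because the 2-OH is locked in a hydrogen bond to the ester carbonyl and is much less acidic and nucleophilic.

**Step 4**
Reactants: 7 methyl 2-hydroxy-4-methoxy-6-propylbenzoate
Product: 8 methyl 2-(benzyloxy)-4-methoxy-6-propylbenzoate
Conditions: BnBr (1.3 eq), K2CO3 (2 eq), KI (cat.), DMF, 70 °C
Reagents that add atoms: benzyl bromide, BrCc1ccccc1
Why: Under forcing Williamson conditions in DMF the chelated 2-OH is benzylated, masking it for the later esterification with a group that hydrogenolysis removes.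

**Step 5**
Reactants: 8 methyl 2-(benzyloxy)-4-methoxy-6-propylbenzoate
Product: 9 2-(benzyloxy)-4-methoxy-6-propylbenzoic acid
Conditions: KOH (10 eq), DMSO/H2O 4:1, 90 °C; then 1 M HCl, 0 °C
Reagents that add atoms: potassium hydroxide, [K+].[OH-]
Why: Poorly solvated hydroxide in aqueous DMSO saponifies the di-ortho-substituted methyl ester, and the benzyl and methyl ethers are inert to base.

**Step 6**
Reactants: 10 3,4,5-trimethoxybenzaldehyde; 11 butyltriphenylphosphonium bromide
Product: 13 1,2,3-trimethoxy-5-(pent-1-en-1-yl)benzene (E/Z mixture), via phosphorus ylide 12 (not isolated)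
Conditions: 11 (1.25 eq), KOtBu (1.25 eq), THF, 0 °C, 30 min; then 10, 0 °C → rt
Reagents that add atoms: none
Why: Wittig olefination of an aromatic aldehyde with a non-stabilised ylide is high-yielding, and the alkene geometry is irrelevant because the double bond is hydrogenated next.

**Step 7**
Reactants: 13 1,2,3-trimethoxy-5-(pent-1-en-1-yl)benzene
Product: 14 1,2,3-trimethoxy-5-pentylbenzene
Conditions: H2 (1 atm), 10% Pd/C, EtOAc, rt
Reagents that add atoms: none
Why: Catalytic hydrogenation saturates the styrenic double bond of both isomers without touching the aryl methyl ethers.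

**Step 8**
Reactants: 14 1,2,3-trimethoxy-5-pentylbenzene
Product: 15 5-pentylbenzene-1,2,3-triol
Conditions: BBr3 (4 eq), CH2Cl2, −78 °C → rt; degassed H2O quench, under N2
Reagents that add atoms: none
Why: Lewis-acid ether cleavage by BBr3 removes all three aryl methyl groups as MeBr; the air-sensitive triol is handled under nitrogen and used at once.

**Step 9**
Reactants: 15 5-pentylbenzene-1,2,3-triol
Product: 16 6-pentyl-2,2-diphenyl-1,3-benzodioxol-4-ol
Conditions: Ph2CCl2 (1.1 eq), Ph2O, 175 °C, 30 min, N2 sweep
Reagents that add atoms: dichlorodiphenylmethane, ClC(Cl)(c1ccccc1)c1ccccc1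
Why: Ketalisation of a vicinal diphenol with the gem-dichloride can only bridge two adjacent oxygens, and by symmetry either adjacent pair gives the same product, leaving exactly one terminal OH free.

**Step 10**
Reactants: 9 2-(benzyloxy)-4-methoxy-6-propylbenzoic acid; 16 6-pentyl-2,2-diphenyl-1,3-benzodioxol-4-ol
Product: 18 6-pentyl-2,2-diphenyl-1,3-benzodioxol-4-yl 2-(benzyloxy)-4-methoxy-6-propylbenzoate, via acid chloride 17 (not isolated)
Conditions: (COCl)2 (1.5 eq), DMF (cat.), CH2Cl2, 0 °C → rt, concentrate (toluene chase); then 16 (1.0 eq), Et3N (2.5 eq), DMAP (0.2 eq), CH2Cl2, 0 °C → rt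
Reagents that add atoms: none
Why: The acid chloride, activated further as its acyl-pyridinium by DMAP (nucleophilic-catalysed acylation), esterifies the single free phenol under basic conditions that the ketal and benzyl ether tolerate.

**Step 11**
Reactants: 18 6-pentyl-2,2-diphenyl-1,3-benzodioxol-4-yl 2-(benzyloxy)-4-methoxy-6-propylbenzoate
Product: 19 Peruvinide C
Conditions: H2 (1 atm), 20% Pd(OH)2/C, EtOAc/THF, rt
Reagents that add atoms: none
Why: Hydrogenolysis cleaves the benzylic C–O bonds of both the benzyl ether and the diphenylmethylene ketal under neutral, non-nucleophilic conditions, so the aryl ester is neither cleaved nor migrated.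

## Compound list

1 | dimethyl malonate | COC(=O)CC(=O)OC | starting material
2 | (E)-hept-3-en-2-one | CCC/C=C/C(C)=O | starting material
3 | dimethyl 2-(2-oxoheptan-4-yl)propanedioate (racemic Michael adduct) | CCCC(CC(C)=O)C(C(=O)OC)C(=O)OC | intermediate
4 | methyl 2-hydroxy-4-oxo-6-propylcyclohex-2-ene-1-carboxylate (racemic, diastereomer mixture) | CCCC1CC(=O)C=C(O)C1C(=O)OC | intermediate
5 | methyl 3-bromo-2-hydroxy-4-oxo-6-propylcyclohex-2-ene-1-carboxylate (racemic) | CCCC1CC(=O)C(Br)=C(O)C1C(=O)OC | intermediate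
6 | methyl 2,4-dihydroxy-6-propylbenzoate | CCCc1cc(O)cc(O)c1C(=O)OC | intermediate
7 | methyl 2-hydroxy-4-methoxy-6-propylbenzoate | CCCc1cc(OC)cc(O)c1C(=O)OC | intermediate
8 | methyl 2-(benzyloxy)-4-methoxy-6-propylbenzoate | CCCc1cc(OC)cc(OCc2ccccc2)c1C(=O)OC | intermediate
9 | 2-(benzyloxy)-4-methoxy-6-propylbenzoic acid | CCCc1cc(OC)cc(OCc2ccccc2)c1C(=O)O | intermediate
10 | 3,4,5-trimethoxybenzaldehyde | COc1cc(C=O)cc(OC)c1OC | starting material
11 | butyltriphenylphosphonium bromide | CCCC[P+](c1ccccc1)(c1ccccc1)c1ccccc1.[Br-] | starting material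
12 | butylidene(triphenyl)phosphorane | CCCC=P(c1ccccc1)(c1ccccc1)c1ccccc1 | intermediate
13 | 1,2,3-trimethoxy-5-(pent-1-en-1-yl)benzene (E/Z mixture) | CCCC=Cc1cc(OC)c(OC)c(OC)c1 | intermediate
14 | 1,2,3-trimethoxy-5-pentylbenzene | CCCCCc1cc(OC)c(OC)c(OC)c1 | intermediate
15 | 5-pentylbenzene-1,2,3-triol | CCCCCc1cc(O)c(O)c(O)c1 | intermediate
16 | 6-pentyl-2,2-diphenyl-1,3-benzodioxol-4-ol | CCCCCc1cc(O)c2OC(c3ccccc3)(c3ccccc3)Oc2c1 | intermediate
17 | 2-(benzyloxy)-4-methoxy-6-propylbenzoyl chloride | CCCc1cc(OC)cc(OCc2ccccc2)c1C(Cl)=O | intermediate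
18 | 6-pentyl-2,2-diphenyl-1,3-benzodioxol-4-yl 2-(benzyloxy)-4-methoxy-6-propylbenzoate | CCCCCc1cc(OC(=O)c2c(OCc3ccccc3)cc(OC)cc2CCC)c2OC(c3ccccc3)(c3ccccc3)Oc2c1 | intermediate
19 | Peruvinide C (2,3-dihydroxy-5-pentylphenyl 2-hydroxy-4-methoxy-6-propylbenzoate) | CCCCCc1cc(O)c(O)c(OC(=O)c2c(O)cc(OC)cc2CCC)c1 | target

## Summary

Total step count: 11.
Longest linear sequence: 7 steps (steps 1, 2, 3, 4, 5, 10, 11 from 1 and 2); the phenol branch is 6 steps (6, 7, 8, 9, 10, 11 from 10 and 11).

Three steps most likely to fail: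

**Step 2 (aromatisation; risk of nuclear over-bromination or incomplete dehydrobromination).** The fallback sets out from 4 and comes back at 6. Instead of fighting over-bromination, 4 is treated with excess Br2 (3 eq) in AcOH at rt so that aromatisation and ring bromination both go to completion, giving methyl 3,5-dibromo-2,4-dihydroxy-6-propylbenzoate F1 as a single crystalline product. Both aryl bromides are then removed by catalytic hydrogenolysis (H2, Pd/C, Et3N, MeOH) to return to 6.

**Step 5 (saponification of the di-ortho-substituted methyl ester; may stall).** The fallback sets out from 8 and comes back at 9. It avoids attack at the hindered acyl carbon by hydroxide altogether. The ester is reduced with LiAlH4 (THF, 0 °C → reflux) to [2-(benzyloxy)-4-methoxy-6-propylphenyl]methanol F2. This is oxidised with activated MnO2 (CH2Cl2, rt) to 2-(benzyloxy)-4-methoxy-6-propylbenzaldehyde F3. Pinnick oxidation (NaClO2, NaH2PO4, 2-methyl-2-butene, t-BuOH/H2O) then gives acid 9.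

**Step 10 (acylation of 16 by the hindered aroyl chloride; may be slow or low-yielding).** The fallback sets out from 9 and comes back at 19. The acid is debenzylated (H2, Pd/C, EtOAc) to 2-hydroxy-4-methoxy-6-propylbenzoic acid F4. This is tied up with acetone (TFAA, TFA, 0 °C → rt) as the activated salicylate acetonide 7-methoxy-2,2-dimethyl-5-propyl-4H-1,3-benzodioxin-4-one F5. The sodium phenoxide of 16 (NaH, THF/DMF, rt → 60 °C) opens this dioxinone with loss of acetone to give 6-pentyl-2,2-diphenyl-1,3-benzodioxol-4-yl 2-hydroxy-4-methoxy-6-propylbenzoate F6. Hydrogenolysis of the ketal (H2, Pd(OH)2/C, EtOAc/THF) then gives 19 directly.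

## Further compounds

F1 | step 2 | methyl 3,5-dibromo-2,4-dihydroxy-6-propylbenzoate | CCCc1c(Br)c(O)c(Br)c(O)c1C(=O)OC
F2 | step 5 | [2-(benzyloxy)-4-methoxy-6-propylphenyl]methanol | CCCc1cc(OC)cc(OCc2ccccc2)c1CO
F3 | step 5 | 2-(benzyloxy)-4-methoxy-6-propylbenzaldehyde | CCCc1cc(OC)cc(OCc2ccccc2)c1C=O
F4 | step 10 | 2-hydroxy-4-methoxy-6-propylbenzoic acid | CCCc1cc(OC)cc(O)c1C(=O)O
F5 | step 10 | 7-methoxy-2,2-dimethyl-5-propyl-4H-1,3-benzodioxin-4-one | CCCc1cc(OC)cc2OC(C)(C)OC(=O)c12
F6 | step 10 | 6-pentyl-2,2-diphenyl-1,3-benzodioxol-4-yl 2-hydroxy-4-methoxy-6-propylbenzoate | CCCCCc1cc(OC(=O)c2c(O)cc(OC)cc2CCC)c2OC(c3ccccc3)(c3ccccc3)Oc2c1
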